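1. Late in the green run the readings level off, at 77% links and 10% rings at 12.0 min. In blue, links plus rings reach 0.245 M against 0.24 M charged, so one product uses one second end group, and these are the limiting reagent there.

| flask | first end groups | second end groups | protic impurity | temperature | remark | time |
|---|---|---|---|---|---|---|
| green | 0.50 M | 0.475 M | 0.050 M | 65 °C | run made earlier |  |
| blue | 0.50 M | 0.24 M | 0.050 M | 76 °C | run made earlier |  |
| violet | 0.50 M | 0.36 M | 0.050 M | 65 °C | run made earlier |  |
| grey | 1 M | 0.475 M | 0.050 M | 76 °C | run made earlier |  |
| zeta | 0.50 M (fed, over 8.0 min) | 0.475 M | 0.0500 M |  | the addition at 40 °C, then warmed to 70 °C; the feed brings no volume worth counting | 20 min |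
| epsilon | 0.50 M | 0.475 M (fed, over 8.0 min) | 0.0500 M | 70 °C | all else is in the flask from the start; the feed brings no volume worth counting | 20 min |
| eta | 0.50 M | 0.475 M | 0.0500 M |  | everything together at the start at 40 °C, warmed to 70 °C at 8.0 min | 20 min |
| delta | 0.50 M | 0.475 M | 0.0500 M | 70 °C | everything together at the start | 20 min |

| run | time / min | links / % | rings / % |
|---|---|---|---|
| green | 0.833 | 42 | 3 |
| green | 2.50 | 60 | 7 |
| green | 4.00 | 69 | 10 |
| green | 6.00 | 73 | 9 |
| green | 10.0 | 76 | 11 |
| green | 12.0 | 77 | 10 |
| blue | 4.00 | 29 | 22 |
| blue | 8.00 | 30 | 18 |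
| blue | 12.0 | 33 | 19 |
| blue | 15.0 | 29 | 16 |
| blue | 20.0 | 29 | 21 |
| blue | 25.0 | 28 | 21 |
| violet | 1.50 | 40 | 5 |
| violet | 5.00 | 54 | 9 |
| violet | 8.00 | 53 | 11 |
| violet | 12.0 | 58 | 11 |
| violet | 20.0 | 58 | 13 |
| violet | 25.0 | 60 | 18 |
| grey | 2.00 | 34 | 9 |
| grey | 6.00 | 35 | 14 |
| grey | 12.0 | 39 | 14 |
| grey | 15.0 | 36 | 15 |
| grey | 25.0 | 32 | 13 |

(scatter of a reading: 2 percentage points)



1. the flask with the highest share of links in links plus rings ("all alike" if they lie within 1.5 percentage points) (zeta / epsilon / eta / delta / all alike)
2. share of links in links plus rings at the end, zeta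
3. share of links in links plus rings at the end, epsilon
4. share of links in links plus rings at the end, eta
5. share of links in links plus rings at the end, delta

2. Take equal making of links and rings as the zero of the scale. I take links over rings, at any moment, as second end groups over some level, so rings formed = level × ln((start + level)/(end + level)). Blue's mean rings of 0.0975 M, out of 0.24 M charged of the second end groups, give a level of 0.0621 M at 76 °C. Green's late rings of 0.0500 M, with 0.0483 M left of the second end groups, give a level of 0.0263 M at 65 °C. 70 °C lies near midway, so there the amount of second end groups at which links and rings form equally fast, the crossover level, is about 0.0404 M.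

3. Temperature: the level is lower at 65 °C than at 76 °C, so by hand a cold start favours eta. Delta starts at 11.7 crossover levels, then runs down through them hot.

4. Feeding second end groups: in green, half of them are used by 0.833 min, a lifetime near 1.20 min at 65 °C. Feed rate times that lifetime holds second end groups plus the crossover level near 0.0714 M in epsilon, which is 0.0309 M of second end groups. By this estimate links are 43.4% of what forms in epsilon, less than the 92.2% at the start of delta, so I put epsilon lowest.

5. Feeding first end groups: in zeta they arrive over the 8.0 min of the cold stage, while eta has them in the flask from the start, and as a judgement without a reckoning I put zeta below eta.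

6. The forecast says eta: zeta 88%, epsilon 72%, eta 92%, delta 83%, on the ground that “Links plus rings therefore stop at the limiting supply”. Its epsilon stands above my share for epsilon.

7. The flasks give eta highest: zeta 87.4%, epsilon 48.9%, eta 90.0%, delta 83.1%. Epsilon lies 23 percentage points under the forecast.

    first end groups + second end groups → links (k = 0.0450 L mol⁻¹ s⁻¹, Ea = 49.0 kJ mol⁻¹)
    first end groups + second end groups → rings, rate k2*[first end groups] as long as [second end groups] is above zero (k = 0.00170 s⁻¹, Ea = 111 kJ mol⁻¹)
    first end groups + protic impurity → quenched substrate (k = 0.0380 L mol⁻¹ s⁻¹, Ea = 62.0 kJ mol⁻¹)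
    first end groups ⇌ dormant form (K = 1.80, k = 4.90 × 10⁻⁴ s⁻¹, Ea = 97.0 kJ mol⁻¹, ΔH = −59.0 kJ mol⁻¹)
    (constants at 70 °C)

Epsilon's feed lasts 11 lifetimes of second end groups, reckoned against everything charged, and at 8.00 min epsilon holds 37.9% rings against 30.9% links, which with the crossover level of 0.0404 M puts second end groups near 0.0329 M as an average weighted by turnover. In eta at 20.0 min, second end groups of 0.0300 M stand at 0.742 crossover levels, and the rate of links over rings there is 0.80.

The readings are simulated from invented constants, and the scatter is random.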